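**Strategy.** Ring B is closed between C7 and C8 at the stage of a C6 ketone (eudesmane numbering: ring A = C1–C5, C10; ring B = C5–C10). The key step exploits two features: C7 lies between the oxygen-bearing C6 and the isopropyl methine C11, and C8 is a primary carbon tethered through C9 to the quaternary C10 of ring A. Methyl cuprate addition to C11 of an (E)-propenyl ketone builds the isopropyl group and releases the C6–C7 Z-enolate regiospecifically; this enolate alkylates at C8 and sets C7. The precursor is a 2-(2-bromoethyl)-2-methyl-6-methylidenecyclohexyl propenyl ketone, made by asymmetric conjugate addition (C10) and an allylboration that sets C5 and creates the C4 methylidene.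

Key step: step 6

Remark on numbering: C14 is the methyl on C10, C15 the methylidene carbon on C4, C11–C13 the isopropyl group on C7.

Assumption: the ligand, catalyst and auxiliary enantiomers named are those expected, by analogy with simpler substrates, to give the drawn configurations; if a sense proved opposite, the antipode would be used.

Step 1
Reactants: 1 3-methylcyclohex-2-en-1-one
Product: 3 (3R)-3-ethenyl-3-methylcyclohex-1-en-1-yl trifluoromethanesulfonate, via dimethylaluminium enolate 2 (not isolated)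
Conditions: CH2=CHMgBr, Me2AlCl, Et2O, 0 °C; then 1, Cu(thiophene-2-carboxylate) (5 mol %), Ph2P–N[(R)-CH(CH3)(2-naphthyl)]2 (10 mol %), Et2O, −30 °C; then Tf2O, −78 → 0 °C
Reagents that add atoms: vinylmagnesium bromide, C=C[Mg]Br; trifluoromethanesulfonic anhydride, O=S(=O)(OS(=O)(=O)C(F)(F)F)C(F)(F)F
Why: Copper-catalysed asymmetric conjugate addition of the alkenylalane (alkenyl transfers in preference to methyl) should create the C10 quaternary centre under ligand control and deliver the C4–C5 aluminium enolate regiospecifically, which is O-sulfonylated by Tf2O.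

Step 2
Reactants: 3 (3R)-3-ethenyl-3-methylcyclohex-1-en-1-yl trifluoromethanesulfonate
Product: 5 (3R)-3-(2-bromoethyl)-3-methylcyclohex-1-en-1-yl trifluoromethanesulfonate, via alkylzirconocene chloride 4 (not isolated)
Conditions: Cp2Zr(H)Cl (1.3 equiv), THF, rt; then NBS, 0 °C
Reagents that add atoms: N-bromosuccinimide, O=C1CCC(=O)N1Br
Why: Hydrozirconation should place zirconium on the terminal carbon of the monosubstituted alkene (the trisubstituted, electron-poor enol triflate is inert), and bromination of the C–Zr bond gives the primary bromide at C8.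

Step 3
Reactants: 5 (3R)-3-(2-bromoethyl)-3-methylcyclohex-1-en-1-yl trifluoromethanesulfonate
Product: 6 2-{[(3R)-3-(2-bromoethyl)-3-methylcyclohex-1-en-1-yl]methyl}-4,4,5,5-tetramethyl-1,3,2-dioxaborolane
Conditions: pinBCH2ZnI (from ICH2Bpin, Zn dust), Pd(PPh3)4 (5 mol %), THF, 40 °C
Reagents that add atoms: [(4,4,5,5-tetramethyl-1,3,2-dioxaborolan-2-yl)methyl]zinc iodide, CC1(C)OB(C[Zn]I)OC1(C)C
Why: Negishi coupling of the alkenyl triflate under zerovalent palladium should give the allylic boronate (C15–B, C4=C5) without touching the unactivated primary bromide.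

Step 4
Reactants: 6 2-{[(3R)-3-(2-bromoethyl)-3-methylcyclohex-1-en-1-yl]methyl}-4,4,5,5-tetramethyl-1,3,2-dioxaborolane; 7 (2E)-but-2-enal
Product: 9 (1S,2E)-1-[(1S,2R)-2-(2-bromoethyl)-2-methyl-6-methylidenecyclohexyl]but-2-en-1-ol, via pinacol borate 8 (not isolated)
Conditions: (R)-TRIP [(R)-3,3'-bis(2,4,6-triisopropylphenyl)-1,1'-binaphthyl-2,2'-diyl hydrogen phosphate] (5 mol %), 4 Å MS, toluene, −30 °C → rt; aq. NaHCO3
Reagents that add atoms: none
Why: Phosphoric-acid-catalysed allylboration through a closed chair transition state: the trans placing of C10 and the CH2B carbon on C4=C5 enforces the anti C5/C6 pair and moves the double bond to the exocyclic C4=C15 position, while the catalyst, reinforcing the small preference for attack anti to the pseudoaxial CH2CH2Br group on C10, selects the C5 face so that C6 ends trans to C9.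

Step 5
Reactants: 9 (1S,2E)-1-[(1S,2R)-2-(2-bromoethyl)-2-methyl-6-methylidenecyclohexyl]but-2-en-1-ol
Product: 10 (2E)-1-[(1S,2R)-2-(2-bromoethyl)-2-methyl-6-methylidenecyclohexyl]but-2-en-1-one
Conditions: activated MnO2 (excess), CH2Cl2, rt
Reagents that add atoms: none
Why: Neutral, heterogeneous allylic alcohol oxidation should give the enone without acid or base, so the doubly activated C5–H is not epimerised and the exocyclic alkene does not move into conjugation; the C6 carbinol centre has served only to relay the C5 configuration.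

Step 6
Reactants: 10 (2E)-1-[(1S,2R)-2-(2-bromoethyl)-2-methyl-6-methylidenecyclohexyl]but-2-en-1-one
Product: 12 (2S,4aR,8aS)-4a-methyl-8-methylidene-2-(propan-2-yl)octahydronaphthalen-1(2H)-one, via lithium Z-enolate 11 (not isolated)
Conditions: Me2CuLi (1.15 equiv; from MeLi, CuI), Et2O, −78 °C; then THF, DMPU, −78 → 0 °C; aq. NH4Cl
Reagents that add atoms: lithium dimethylcuprate, [Li+].C[Cu-]C
Why: Michael-initiated ring closure: Me2CuLi transfers methyl to C11 of the s-cis (E)-enone, which completes the isopropyl group and gives the lithium Z-enolate 11 at C6–C7 without any base, so the acidic C5–H between the carbonyl and the exocyclic alkene is never removed. On warming with DMPU, C7 of the enolate displaces bromide at C8 (SN2), the closest known reaction type being tandem cuprate conjugate addition–intramolecular enolate alkylation. Ring B closes in the 6-(enolendo)-exo-tet mode, which is geometrically allowed for carbon and is expected to outrun six-membered O-alkylation with a lithium counter-ion and a soft bromide. C7 is the only new stereocentre: in the chair-like transition state imposed by the trans C5/C10 pair (C5–H and C10–CH3 axial), C8 reaches the enolate face on which C10 lies, and the isopropyl group, trans to C5 in the Z-enolate, ends equatorial (7S). The step needs conjugate addition to precede attack on the bromide, secured by the far higher rate of cuprate addition to an enone at −78 °C, and it needs the Z-enolate, secured by the s-cis preference of an enone whose acyl substituent (C5) is a hindered branched carbon.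

Step 7
Reactants: 12 (2S,4aR,8aS)-4a-methyl-8-methylidene-2-(propan-2-yl)octahydronaphthalen-1(2H)-one
Product: 13 (1S,2S,4aR,8aS)-4a-methyl-8-methylidene-2-(propan-2-yl)decahydronaphthalen-1-ol
Conditions: Li, NH3(l), THF, MeOH, −78 °C; then NH4Cl
Reagents that add atoms: none
Why: Dissolving-metal reduction of the ketone passes through a carbinyl anion that is protonated in its more stable form and should give the equatorial C6 alcohol (trans to the axial C10 methyl), whereas hydride reagents would attack from the open equatorial side and give the axial epimer; the isolated 1,1-disubstituted alkene is not reduced.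

Step 8
Reactants: 13 (1S,2S,4aR,8aS)-4a-methyl-8-methylidene-2-(propan-2-yl)decahydronaphthalen-1-ol; 14 2,2-dimethyl-1,3-dioxane-4,6-dione
Product: 15 3-{[(1S,2S,4aR,8aS)-4a-methyl-8-methylidene-2-(propan-2-yl)decahydronaphthalen-1-yl]oxy}-3-oxopropanoic acid
Conditions: toluene, 100 °C
Reagents that add atoms: none
Why: Thermal acylation of the hindered secondary alcohol by the cyclic acylal with loss of acetone should give the malonic half-ester without coupling reagents or protecting groups.

Step 9
Reactants: 15 3-{[(1S,2S,4aR,8aS)-4a-methyl-8-methylidene-2-(propan-2-yl)decahydronaphthalen-1-yl]oxy}-3-oxopropanoic acid; 16 4-hydroxybenzaldehyde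
Product: 18 (1S,2S,4aR,8aS)-4a-methyl-8-methylidene-2-(propan-2-yl)decahydronaphthalen-1-yl (2E)-3-(4-hydroxyphenyl)prop-2-enoate, via arylidene malonic half-ester 17 (not isolated)
Conditions: pyridine, piperidine (10 mol %), 70 °C
Reagents that add atoms: none
Why: Knoevenagel–Doebner condensation: amine-catalysed condensation of the malonic half-ester with the aldehyde and decarboxylation in pyridine should give the (E)-cinnamate directly, the free phenol and the exocyclic alkene being tolerated.

**Compound list**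

1 | 3-methylcyclohex-2-en-1-one | CC1=CC(=O)CCC1 | starting material
2 | dimethylaluminium (3R)-3-ethenyl-3-methylcyclohex-1-en-1-olate | C=C[C@@]1(C)CCCC(O[Al](C)C)=C1 | intermediate
3 | (3R)-3-ethenyl-3-methylcyclohex-1-en-1-yl trifluoromethanesulfonate | C=C[C@@]1(C)CCCC(OS(=O)(=O)C(F)(F)F)=C1 | intermediate
4 | chlorobis(cyclopentadienyl){2-[(1R)-1-methyl-3-(trifluoromethanesulfonyloxy)cyclohex-2-en-1-yl]ethyl}zirconium | Cl[Zr](CC[C@@]1(C)CCCC(OS(=O)(=O)C(F)(F)F)=C1)(C1C=CC=C1)C1C=CC=C1 | intermediate
5 | (3R)-3-(2-bromoethyl)-3-methylcyclohex-1-en-1-yl trifluoromethanesulfonate | BrCC[C@@]1(C)CCCC(OS(=O)(=O)C(F)(F)F)=C1 | intermediate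
6 | 2-{[(3R)-3-(2-bromoethyl)-3-methylcyclohex-1-en-1-yl]methyl}-4,4,5,5-tetramethyl-1,3,2-dioxaborolane | BrCC[C@@]1(C)CCCC(CB2OC(C)(C)C(C)(C)O2)=C1 | intermediate
7 | (2E)-but-2-enal | C/C=C/C=O | starting material
8 | 2-{[(1S,2E)-1-[(1S,2R)-2-(2-bromoethyl)-2-methyl-6-methylidenecyclohexyl]but-2-en-1-yl]oxy}-4,4,5,5-tetramethyl-1,3,2-dioxaborolane | C=C1CCC[C@](C)(CCBr)[C@H]1[C@H](/C=C/C)OB1OC(C)(C)C(C)(C)O1 | intermediate
9 | (1S,2E)-1-[(1S,2R)-2-(2-bromoethyl)-2-methyl-6-methylidenecyclohexyl]but-2-en-1-ol | C=C1CCC[C@](C)(CCBr)[C@H]1[C@H](/C=C/C)O | intermediate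
10 | (2E)-1-[(1S,2R)-2-(2-bromoethyl)-2-methyl-6-methylidenecyclohexyl]but-2-en-1-one | C=C1CCC[C@](C)(CCBr)[C@H]1C(=O)/C=C/C | intermediate
11 | lithium (1Z)-1-[(1S,2R)-2-(2-bromoethyl)-2-methyl-6-methylidenecyclohexyl]-3-methylbut-1-en-1-olate | C=C1CCC[C@](C)(CCBr)[C@H]1/C([O-])=C/C(C)C.[Li+] | intermediate
12 | (2S,4aR,8aS)-4a-methyl-8-methylidene-2-(propan-2-yl)octahydronaphthalen-1(2H)-one | C=C1CCC[C@]2(C)CC[C@@H](C(C)C)C(=O)[C@@H]12 | intermediate
13 | (1S,2S,4aR,8aS)-4a-methyl-8-methylidene-2-(propan-2-yl)decahydronaphthalen-1-ol | C=C1CCC[C@]2(C)CC[C@@H](C(C)C)[C@H](O)[C@@H]12 | intermediate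
14 | 2,2-dimethyl-1,3-dioxane-4,6-dione | CC1(C)OC(=O)CC(=O)O1 | starting material
15 | 3-{[(1S,2S,4aR,8aS)-4a-methyl-8-methylidene-2-(propan-2-yl)decahydronaphthalen-1-yl]oxy}-3-oxopropanoic acid | C=C1CCC[C@]2(C)CC[C@@H](C(C)C)[C@H](OC(=O)CC(=O)O)[C@@H]12 | intermediate
16 | 4-hydroxybenzaldehyde | O=Cc1ccc(O)cc1 | starting material
17 | 2-[(4-hydroxyphenyl)methylidene]-3-{[(1S,2S,4aR,8aS)-4a-methyl-8-methylidene-2-(propan-2-yl)decahydronaphthalen-1-yl]oxy}-3-oxopropanoic acid | C=C1CCC[C@]2(C)CC[C@@H](C(C)C)[C@H](OC(=O)C(=Cc3ccc(O)cc3)C(=O)O)[C@@H]12 | intermediate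
18 | (1S,2S,4aR,8aS)-4a-methyl-8-methylidene-2-(propan-2-yl)decahydronaphthalen-1-yl (2E)-3-(4-hydroxyphenyl)prop-2-enoate | C=C1CCC[C@]2(C)CC[C@@H](C(C)C)[C@H](OC(=O)/C=C/c3ccc(O)cc3)[C@@H]12 | target

**Step count.** Total: 9 steps. Longest linear sequence: 9 steps (1 → 18).

**Steps most likely to fail**

Step 6 (key step). The cuprate may add through the s-trans conformer of the enone, which would give the E-enolate and hence the C7 epimer, or methyl may be transferred to the C8 bromide before ring closure. The fallback sets out from 6 and returns at 11. Allylboration of 3-methylbutanal with 6 under the conditions of step 4 should give, through the pinacol borate 2-{(1S)-1-[(1S,2R)-2-(2-bromoethyl)-2-methyl-6-methylidenecyclohexyl]-3-methylbutoxy}-4,4,5,5-tetramethyl-1,3,2-dioxaborolane F1, the saturated alcohol (1S)-1-[(1S,2R)-2-(2-bromoethyl)-2-methyl-6-methylidenecyclohexyl]-3-methylbutan-1-ol F2. Oxidation with 1,1,1-triacetoxy-1,1-dihydro-1,2-benziodoxol-3(1H)-one buffered with NaHCO3 should give the isobutyl ketone 1-[(1S,2R)-2-(2-bromoethyl)-2-methyl-6-methylidenecyclohexyl]-3-methylbutan-1-one F3. LiN(SiMe3)2 in THF at −78 °C should then remove a C7 proton (the C5 proton is tertiary and shielded by the quaternary C10) to give the same Z-enolate 11, which closes to 12 as in step 6.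

Step 4. Facial control at C5 may be poor (attack syn to the CH2CH2Br group gives the C5,C6-diastereomer), or addition of the hindered boronate may be slow. The fallback sets out from 6 and returns at 9, with a boron-bound auxiliary in place of the catalyst. KHF2 in aqueous methanol should convert 6 into potassium trifluoro{[(3R)-3-(2-bromoethyl)-3-methylcyclohex-1-en-1-yl]methyl}borate F4. Me3SiCl and diisopropyl (2S,3S)-tartrate should then give the tartrate boronate diisopropyl (4S,5S)-2-{[(3R)-3-(2-bromoethyl)-3-methylcyclohex-1-en-1-yl]methyl}-1,3,2-dioxaborolane-4,5-dicarboxylate F5. Its reaction with 7 in toluene at −78 °C over 4 Å sieves runs through the same chair under reagent control and, after hydrolysis of the tartrate borate of 9 F6, returns 9.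

Step 1. Enantioselectivity may be low or methyl transfer may compete with the unsubstituted vinylalane. The fallback sets out from 1 and returns at 3. Hydroalumination of ethynyltrimethylsilane with iBu2AlH should give diisobutyl[1-(trimethylsilyl)ethenyl]alane F7. This should add to 1 under Cu(OTf)2 (5 mol %) and a chiral sulfonate-bearing imidazolinium salt (carbene precursor) to give diisobutylaluminium (3S)-3-methyl-3-[1-(trimethylsilyl)ethenyl]cyclohex-1-en-1-olate F8. Tf2O should give (3S)-3-methyl-3-[1-(trimethylsilyl)ethenyl]cyclohex-1-en-1-yl trifluoromethanesulfonate F9, and CF3CO2H in CH2Cl2 should remove the silyl group to return 3.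

**Further compounds**

F1 | step 6 | 2-{(1S)-1-[(1S,2R)-2-(2-bromoethyl)-2-methyl-6-methylidenecyclohexyl]-3-methylbutoxy}-4,4,5,5-tetramethyl-1,3,2-dioxaborolane | C=C1CCC[C@](C)(CCBr)[C@H]1[C@H](CC(C)C)OB1OC(C)(C)C(C)(C)O1
F2 | step 6 | (1S)-1-[(1S,2R)-2-(2-bromoethyl)-2-methyl-6-methylidenecyclohexyl]-3-methylbutan-1-ol | C=C1CCC[C@](C)(CCBr)[C@H]1[C@H](CC(C)C)O
F3 | step 6 | 1-[(1S,2R)-2-(2-bromoethyl)-2-methyl-6-methylidenecyclohexyl]-3-methylbutan-1-one | C=C1CCC[C@](C)(CCBr)[C@H]1C(=O)CC(C)C
F4 | step 4 | potassium trifluoro{[(3R)-3-(2-bromoethyl)-3-methylcyclohex-1-en-1-yl]methyl}borate | [K+].F[B-](F)(F)CC1=C[C@@](C)(CCBr)CCC1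
F5 | step 4 | diisopropyl (4S,5S)-2-{[(3R)-3-(2-bromoethyl)-3-methylcyclohex-1-en-1-yl]methyl}-1,3,2-dioxaborolane-4,5-dicarboxylate | BrCC[C@@]1(C)CCCC(CB2O[C@H](C(=O)OC(C)C)[C@H](O2)C(=O)OC(C)C)=C1
F6 | step 4 | diisopropyl (4S,5S)-2-{[(1S,2E)-1-[(1S,2R)-2-(2-bromoethyl)-2-methyl-6-methylidenecyclohexyl]but-2-en-1-yl]oxy}-1,3,2-dioxaborolane-4,5-dicarboxylate | C=C1CCC[C@](C)(CCBr)[C@H]1[C@H](/C=C/C)OB1O[C@H](C(=O)OC(C)C)[C@H](O1)C(=O)OC(C)C
F7 | step 1 | diisobutyl[1-(trimethylsilyl)ethenyl]alane | C=C([Si](C)(C)C)[Al](CC(C)C)CC(C)C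
F8 | step 1 | diisobutylaluminium (3S)-3-methyl-3-[1-(trimethylsilyl)ethenyl]cyclohex-1-en-1-olate | C=C([Si](C)(C)C)[C@@]1(C)CCCC(O[Al](CC(C)C)CC(C)C)=C1
F9 | step 1 | (3S)-3-methyl-3-[1-(trimethylsilyl)ethenyl]cyclohex-1-en-1-yl trifluoromethanesulfonate | C=C([Si](C)(C)C)[C@@]1(C)CCCC(OS(=O)(=O)C(F)(F)F)=C1
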